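If we want the quick number you asked for, the concentration to watch is [incoming ligand]: we take the loss of complex with one exchanged as pseudo-first-order, with a rate proportional to it, and at fixed equivalents it grows with the charge.

| flask | starting complex | incoming ligand | remark | time |
|---|---|---|---|---|
| ash | 6 mM | 3.4 equiv | run made earlier |  |
| elm | 6 mM | 2.5 equiv | run made earlier |  |
| theta | 6.0 mM | 5.00 equiv |  | 30 h |
| delta | 12 mM | 5.00 equiv |  | 30 h |
| eta | 20 mM | 5.00 equiv |  | 30 h |

| run | time / h | complex with one exchanged / % | starting complex / % |
|---|---|---|---|
| ash | 4.00 | 69.3 | 28.6 |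
| ash | 8.00 | 83.1 | 9.0 |
| ash | 10.0 | 84.5 | 5.9 |
| ash | 15.0 | 82.7 | 2.4 |
| ash | 20.0 | 79.6 | 0.7 |
| elm | 4.00 | 57.9 | 40.3 |
| elm | 8.00 | 76.7 | 19.0 |
| elm | 10.0 | 79.7 | 13.1 |
| elm | 15.0 | 84.8 | 5.6 |
| elm | 20.0 | 84.2 | 3.2 |

(each reading ± 0.5 percentage points)

- "hardly changes" means that all values lie within two and a half points (for a concentration: within two and a half percent of the largest)

- [complex with one exchanged] at the end for theta, delta, eta, in this order
- the shape of the row from first to last (falls all the way / rises all the way / falls, then rises / hardly changes / rises, then falls)

In ash the first exchange leaves the sum of starting complex and complex with one exchanged as it is, so we read a fall of that sum as a second exchange. Between 10.0 h and 20.0 h that sum falls by 10 percentage points. At mid-interval complex with one exchanged reads 82.7% and [incoming ligand] is near 13.6 mM, counting one ligand per exchanged complex and a further one per complex gone on. This reads as 775 mM·h for the halving dose, the time integral of [incoming ligand] that brings complex with one exchanged to half by the second exchange. The smaller loss in elm reads 954 mM·h, a poorer reading, so we keep ash.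

Our own reckoning takes a mean ligand use of 1.50 equivalents over 30 h and multiplies each charge by the surviving fraction. That gives 3.41 mM, 3.89 mM and 3.06 mM. Your forecast says 3.3 mM, 3.7 mM and 2.9 mM, rises, then falls: “The intermediate passes through a maximum.” We share the shape, and at eta ours stands higher than yours.

The flasks give 3.36 mM, 4.03 mM and 3.87 mM, rises, then falls.

    starting complex + incoming ligand → leaving ligand + complex with one exchanged (k = 0.00490 M⁻¹ s⁻¹)
    complex with one exchanged + incoming ligand → leaving ligand + complex with two exchanged (k = 2.60 × 10⁻⁴ M⁻¹ s⁻¹)
    complex with two exchanged + incoming ligand → leaving ligand + complex with three exchanged (k = 3.90 × 10⁻⁴ M⁻¹ s⁻¹)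
    complex with three exchanged + incoming ligand ⇌ leaving ligand + complex with four exchanged (K = 9.00, k = 5.60 × 10⁻⁴ M⁻¹ s⁻¹)

In eta, incoming ligand stood at 58.6% of its charge at 15.0 h; taking that as the mean, the dose is 1760 mM·h, and the halving dose gives 4.15 mM against 3.87 mM. In theta the same reckoning gives 3.31 mM against 3.36 mM. Part of what keeps eta this high is the consumption of incoming ligand, together with the hour of the reading: with ligand held at its charge eta ends at 1.27 mM, and read at 300 h it stands at 0.00383 mM.

(All runs come from a simulation from invented constants.)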